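The question for the flask was how much first product would stand at 5.0 d, and whether more gas would raise it.

| setting | south | west | flask |
|---|---|---|---|
| substrate | 0.80 M | 1.8 M | 1.2 M |
| gas | 200 mM (held) | 200 mM (held) | 200 mM (held) |
| remark | run made earlier | run made earlier |  |
| time |  |  | 5.0 d |

| run | time / d | first product / % |
|---|---|---|
| south | 0.167 | 6.3 |
| south | 0.500 | 21.3 |
| south | 0.833 | 34.9 |
| south | 1.25 | 47.3 |
| south | 1.67 | 57.8 |
| south | 2.50 | 61.2 |
| south | 3.00 | 54.8 |
| west | 0.417 | 12.3 |
| west | 0.833 | 22.3 |
| west | 1.25 | 30.3 |
| west | 1.67 | 39.4 |
| west | 2.00 | 45.2 |
| west | 2.50 | 50.0 |
| west | 3.00 | 52.3 |

(each reading ± 1 percentage point)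

* the first product standing at 5.0 d, as a percentage of the substrate charged
* the change that raises the amount of first product at 5.0 d, in percent of the substrate charged most ("none" if none brings more than 2 percentage points) (alder / ash / none)
* amount of first product at 5.0 d, in percent of the substrate charged, after ash

- alder: doubling the saturation concentration of gas, all else as stated
- ash: doubling the transfer coefficient of the gas, all else as stated

- at the start none of the gas is in solution

For whoever took over the bench, I first read the early rates of making first product from the runs:

south: 0.341 M/d
west: 0.531 M/d
flask, placed between them by its charge: 0.417 M/d

I then reckoned for the flask: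

rate × time / c(substrate) = 1.74

I called this the gas dose, the equivalents of gas per substrate charged if the early rate held.

The south run gave its highest reading, 61.2 %, at a dose of 1.06, and had fallen to 54.8 % at 1.28. The flask would stand further along at 5.0 d, since its dose was larger than 1.28. Extending that fall, I told them to expect 41.0 % and to leave the gas alone.

The forecast gave 42 %, 34 % after ash, and best change none, holding that “faster gas supply only destroys product”.

The flask gave 36.1 %, 21.8 % after ash, and best change none. Alder moved it by −29 percentage points, ash by −14 points.

    substrate + partner → first product + by-product (k = 0.340 /M/h)
    partner + first product → bis adduct + by-product (k = 0.0771 /M/h)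
    partner + bis adduct → triple product + by-product (k = 0.0551 /M/h)
    gas ⇌ partner, rate k4*(csat - [partner]) (kL = 0.150 /h)
    first product + by-product → side product (k = 0.00426 /M/h)

At 5.00 d in the flask, the step from substrate used partner at 0.26 of the rate of the step from first product. Counting one gas for each first product and side product, two for each bis adduct and 3 for each triple product, the flask had taken 1.47 equivalents, less than my dose of 1.74. For a neighbour flask with 0.72 M of substrate, the same line, carried below the south run, gives a dose of 2.26, larger than the dose of the flask, so I expected less first product in the neighbour. The neighbour gave 30.4 %, against 36.1 % in the flask.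

The numbers in the tables stem from a simulated flask with made-up constants; scatter was added.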